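**Count turnovers.** Decide first to count targets per catalyst rather than hours, and give every amount of target as a fraction of the starting material charged.

| flask | starting material | partner | free catalyst | time |
|---|---|---|---|---|
| ochre | 0.150 M | 0.120 M | 0.00150 M |  |
| grey | 0.150 M | 0.0600 M | 0.00150 M |  |
| violet | 0.150 M | 0.120 M | 0.00300 M |  |
| red | 0.0750 M | 0.120 M | 4.90 × 10⁻⁴ M | 3.2 h |

| run | time / h | [target] / M |
|---|---|---|
| ochre run | 0.13 | 0.0138 |
| ochre run | 0.20 | 0.0166 |
| ochre run | 0.32 | 0.0270 |
| ochre run | 0.51 | 0.0323 |
| ochre run | 0.81 | 0.0416 |
| ochre run | 1.3 | 0.0490 |
| ochre run | 2.0 | 0.0552 |
| ochre run | 3.2 | 0.0596 |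
| grey run | 0.13 | 0.0076 |
| grey run | 0.20 | 0.0145 |
| grey run | 0.32 | 0.0160 |
| grey run | 0.51 | 0.0206 |
| grey run | 0.81 | 0.0220 |
| grey run | 1.3 | 0.0348 |
| grey run | 2.0 | 0.0389 |
| grey run | 3.2 | 0.0459 |
| violet run | 0.13 | 0.0220 |
| violet run | 0.20 | 0.0334 |
| violet run | 0.32 | 0.0465 |
| violet run | 0.51 | 0.0573 |
| violet run | 0.81 | 0.0746 |
| violet run | 1.3 | 0.0875 |
| violet run | 2.0 | 0.0955 |
| violet run | 3.2 | 0.1066 |

(scatter of a reading: 0.002 M)

- Overall: starting material + partner -> target, with free catalyst as catalyst.
- Constant volume, constant temperature.
- An order is taken over about fifteen percent of the charge, up and down.

1. the power of [free catalyst] that the first rate follows, about the charge of the ochre run; measure it at two percent of starting material made into target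
2. the power of [partner] that the first rate follows, about the charge of the ochre run; measure it at two percent of starting material made into target
3. target in the red run at 3.2 h, as a share of the starting material charged

**Main step.** Suppose starting material and partner turn into target on a catalyst that lasts. The ceiling is then the charge of the limiting reagent. In the ochre run that is the partner, which allows 80.0%. In the red run it is the starting material, which allows the whole charge. But the ochre run reads 39.7% at 3.2 h, and it gained 2.93% over its last 1.20 h.

**Dying catalyst.** Now let the catalyst be lost as it works. Each catalyst then delivers a limited count, and the ochre run reads 39.7 as its turnover count, the target made per catalyst charged by 3.2 h. The ochre first reading gives a rate, and the final target over that rate gives a lifetime of 0.561 h, so 3.2 h spans 5.70 lifetimes. I therefore treat the ochre count as close to finished.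

**Partner drain.** Last, the partner is drawn down as well. By 3.2 h the grey run has used 76.5% of its partner and the violet run 88.8%, against 49.7% in the ochre run. Their counts read lower, at 30.6 and 35.5. The red run should use 16.2% of its partner, so I take the ochre count as the guide, from the run with the lowest partner use of the three.

**My reckoning.** The ochre, grey and violet runs share one charge of starting material, so carrying the count to the red charge is my assumption. The count times the red catalyst, over the red starting material, gives 26.0%. I commit to no orders, since the scatter is 14.5% of the first ochre reading.

**The forecast.** The forecast, reasoning that “the catalyst is probably dying”, gives 0.87 for the catalyst order, 0.7 for the partner order and 29% for the red run.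

**The flask.** The catalyst order comes to 1.0 and the partner order to 0.92, and the red run gives 26.8%.

    free catalyst + starting material → loaded catalyst + by-product (4788 L mol⁻¹ h⁻¹)
    loaded catalyst + partner → target + free catalyst (716.4 L mol⁻¹ h⁻¹)
    free catalyst + starting material → spent catalyst + starting material (115.2 L mol⁻¹ h⁻¹)

**Why it stops.** The red run made 41.1 targets per catalyst charged, and in the scheme free catalyst meets starting material on both competing paths, whose constants stand in the ratio 41.6. The main reason the red run stands at 26.8% at 3.2 h is the path to spent catalyst, since the same run without that path reaches 88.1% at that time. In the violet run, the ochre count times the doubled catalyst allows 79.5%, which is past half of the starting material, and the violet run reaches that half at 0.849 h.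

The runs come from a simulation for substances that don't exist, and the scatter is random.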